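(The data are calculated for substances that don't exist.)

Start from a ratio: ochre's molar pace of D over amber's, counted as amount per minute, not percent per minute.

the same everywhere: X 180 mM (held)

| run | Q | temperature | remark | time |
|---|---|---|---|---|
| amber | 0.42 M | 10 °C | run made earlier |  |
| ochre | 0.66 M | 43 °C | run made earlier |  |
| south | 0.30 M | 55 °C |  | 25 min |
| east | 0.30 M | −5 °C |  | 25 min |
| north | 0.30 M | 25 °C |  | 25 min |

| run | time / min | D / % |
|---|---|---|
| amber | 20.0 | 2.6 |
| amber | 60.0 | 29.0 |
| amber | 120 | 65.8 |
| amber | 180 | 89.8 |
| amber | 240 | 97.3 |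
| ochre | 10.0 | 63.8 |
| ochre | 20.0 | 99.0 |
| ochre | 25.0 | 101.4 |
| ochre | 40.0 | 99.2 |
| ochre | 50.0 | 101.2 |

(scatter of a reading: 1 percentage point)

1. which flask leads in amount of D, in percent of the Q charged ("all alike" within 1.5 percentage points) (south / east / north / all alike)
2. how much D is there at the end, in percent of the Q charged: south
3. how much D is there at the end, in percent of the Q charged: east
4. how much D is there at the end, in percent of the Q charged: north

- at the start none of X is in solution

1. Ochre stays near the whole charge, at 99.0% after 20.0 min and 101.2% after 50.0 min, so you take that as the ceiling and ask how fast each flask approaches it.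

2. Amber's straight middle reads 2.58 mM min⁻¹, and ochre's first stretch reads 42.1 mM min⁻¹, a ratio of 16.3. Q and temperature differ between these runs. The logarithm of that ratio over the gap in inverse temperature is 7580 K: this is the pace steepness.

3. Upper end of the bracket: suppose molar pace carries over, so percent runs faster at a smaller charge. A flask minute is then worth exp(steepness × gap) × (amber charge / flask charge) amber minutes. For north that is 5.38, so 25 min in north matches 135 min of amber, where interpolation gives 71.6%.

4. Lower end of the bracket: suppose percent pace carries over and the charge drops out. The steepness becomes 6350 K, north matches 77.3 min of amber, and interpolation gives 39.6%.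

5. Amber's straight middle looks like a fixed molar feed, so my own figure for north is the upper end, 71.6%.

6. The forecast puts south first, with south 99%, east 1% and north 50%. That north figure lies inside the bracket, and its range runs from 33% to 68%. It notes: “Lower Q may raise the percentage.”

7. North gives 74.4%, which is 2.8 percentage points above the upper end of the bracket; south gives 100% and leads, and east gives 0.0557%. At 25.0 min, north still holds 25.1% as Z, a species on the way to D, with 0.190% as Q. The same steepness gives east 0.313 amber minutes per minute, so 25 min there matches 7.83 min of amber, short of amber's first reading at 20.0 min.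

    Q → Z (k = 0.00710 s⁻¹, Ea = 94.0 kJ mol⁻¹)
    J → G (k = 0.00190 s⁻¹, Ea = 88.0 kJ mol⁻¹)
    Z + G → D (k = 0.0120 M⁻¹ s⁻¹, Ea = 56.0 kJ mol⁻¹)
    Q ⇌ L (K = 0.350, k = 0.00130 s⁻¹, Ea = 79.0 kJ mol⁻¹, ΔH = −43.0 kJ mol⁻¹)
    X ⇌ J, rate k5*(csat - [J]) (kL = 0.00730 s⁻¹)
    (constants at 25 °C)

8. Read south at 6.0 min. The two ends of the bracket match 130 min and 330 min of amber, which is from 69.9% up to past amber's last reading of 97.3%. The computed reading is 87.0%, with 13.0% as Z.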